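**Retrosynthetic overview**

1. Target ⇒ (S)-2-methyl-2-(10-phenyldecyl)oxirane + α-angelica lactone. The oxirane is expanded to the oxolane by insertion of the furanone C5–C4 unit into its CH2–O bond (C–C bond by SN2 opening, C–O bond by oxa-Michael closure); this sets C6a and C3a.
2. Oxirane ⇒ 12-phenyldodecan-2-one by catalytic asymmetric Corey–Chaykovsky methylene transfer (sets C5).
3. Ketone ⇒ 8-phenyloct-1-ene + methyl vinyl ketone (hydrozirconation, copper-catalysed conjugate addition).
4. 8-Phenyloct-1-ene ⇒ 1,7-octadiene + bromobenzene (hydroboration, B-alkyl Suzuki–Miyaura coupling).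
5. Ring order: oxirane (step 3), then oxolane by ring expansion (step 4); the lactone ring arrives intact with α-angelica lactone and becomes fused in that same step.

Assumption: the chiral ligand in step 3 is named as the antipode taken to give the configuration drawn; if the sense of induction proves opposite, the mirror-image ligand is used.

**Route**

Step 1
Reactants: 1 octa-1,7-diene; 2 bromobenzene
Product: 4 oct-7-en-1-ylbenzene, via B-(oct-7-en-1-yl)-9-borabicyclo[3.3.1]nonane 3 (not isolated)
Conditions: 1 (4 equiv), 9-BBN (1.0 equiv), THF, 0 °C to rt; excess 1 evaporated; then 2 (0.9 equiv), PdCl2(dppf) (3 mol%), 3 M aq NaOH, THF, 65 °C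
Reagents that add atoms: none
Why: Anti-Markovnikov hydroboration of one terminal alkene (diene in excess to favour the mono-adduct) followed by B-alkyl Suzuki–Miyaura coupling with the aryl bromide; no stereocentre is formed.

Step 2
Reactants: 4 oct-7-en-1-ylbenzene; 5 but-3-en-2-one (methyl vinyl ketone)
Product: 7 12-phenyldodecan-2-one, via chloro(8-phenyloctyl)zirconocene 6 (not isolated)
Conditions: Cp2Zr(H)Cl (1.2 equiv), THF, rt; then 5 (1.5 equiv), CuBr·SMe2 (10 mol%), 40 °C; 1 M aq HCl
Reagents that add atoms: none
Why: Hydrozirconation puts zirconium on the terminal carbon, and copper-catalysed transmetalation with conjugate addition (Schwartz–Wipf protocol) transfers the primary alkyl group to the β-carbon of the enone; no stereocentre is formed.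

Step 3
Reactants: 7 12-phenyldodecan-2-one
Product: 8 (2S)-2-methyl-2-(10-phenyldecyl)oxirane
Conditions: Me3S(O)I (1.2 equiv), NaH (1.2 equiv), THF; LaLi3[(S)-1,1'-binaphthalene-2,2'-diolate]3 (5 mol%), tris(2,4,6-trimethoxyphenyl)phosphine oxide (5 mol%), 5 Å MS, THF, rt
Reagents that add atoms: trimethylsulfoxonium iodide, C[S+](C)(C)=O.[I-] (delivers CH2 through its ylide)
Why: Catalytic asymmetric Corey–Chaykovsky epoxidation, in which the lanthanum–lithium binaphthoxide complex binds the methyl ketone and the sulfoxonium ylide and delivers CH2 to one carbonyl face (methyl ketones are the substrate class that gives about 91–97% ee); this sets C5 of the target as S.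

Step 4
Reactants: 8 (2S)-2-methyl-2-(10-phenyldecyl)oxirane; 9 5-methylfuran-2(3H)-one (α-angelica lactone)
Product: 11 (3aR,5S,6aR)-5,6a-dimethyl-5-(10-phenyldecyl)tetrahydrofuro[3,2-b]furan-2(3H)-one (plakortolide ether), via hydroxy butenolide 10 (not isolated)
Conditions: Et2Zn (20 mol%), ProPhenol (10 mol%, used as whichever enantiomer delivers 10; 2,6-bis{[2-(hydroxydiphenylmethyl)pyrrolidin-1-yl]methyl}-4-methylphenol), 4 Å MS, toluene, 60 °C, 9 (3 equiv) added over 12 h; then DBU (0.2 equiv), rt
Reagents that add atoms: none
Why: Proposed new method: the dinuclear zinc complex formed from Et2Zn and ProPhenol deprotonates 9 to a zinc 2-furanolate and binds the oxirane oxygen at its second zinc, so that the furanolate γ-carbon (C5, the site that reacts in the known zinc–ProPhenol vinylogous Michael additions of butenolides) opens 8 by SN2 attack at the unhindered CH2 with the quaternary carbon of 8 untouched, and the resulting zinc alkoxide 10 closes by 5-exo-trig oxa-Michael addition onto the new butenolide, which expands the oxirane to the oxolane by net insertion of the furanone C5–C4 unit into the CH2–O bond in a stepwise ionic sequence; the catalyst pocket selects the furanolate face (6a-R), the obligatory cis ring fusion then fixes 3a-R, and the closest known reactions are the malonate–epoxide lactone annulation, the direct γ-selective additions of α-angelica lactone under bifunctional catalysis and the base-induced oxa-Michael closure of γ-(2-hydroxyalkyl)butenolides.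

**Compound list**

1 | octa-1,7-diene | C=CCCCCC=C | starting material
2 | bromobenzene | Brc1ccccc1 | starting material
3 | B-(oct-7-en-1-yl)-9-borabicyclo[3.3.1]nonane | C=CCCCCCCB1C2CCCC1CCC2 | intermediate
4 | oct-7-en-1-ylbenzene (8-phenyloct-1-ene) | C=CCCCCCCc1ccccc1 | intermediate
5 | but-3-en-2-one | CC(=O)C=C | starting material
6 | chloro(8-phenyloctyl)zirconocene | Cl[Zr](CCCCCCCCc1ccccc1)(C1C=CC=C1)C1C=CC=C1 | intermediate
7 | 12-phenyldodecan-2-one | CC(=O)CCCCCCCCCCc1ccccc1 | intermediate
8 | (2S)-2-methyl-2-(10-phenyldecyl)oxirane | C[C@]1(CCCCCCCCCCc2ccccc2)CO1 | intermediate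
9 | 5-methylfuran-2(3H)-one (α-angelica lactone) | CC1=CCC(=O)O1 | starting material
10 | (5R)-5-[(2S)-2-hydroxy-2-methyl-12-phenyldodecyl]-5-methylfuran-2(5H)-one (present as its zinc alkoxide) | C[C@](O)(CCCCCCCCCCc1ccccc1)C[C@@]1(C)OC(=O)C=C1 | intermediate
11 | (3aR,5S,6aR)-5,6a-dimethyl-5-(10-phenyldecyl)tetrahydrofuro[3,2-b]furan-2(3H)-one (plakortolide ether) | C[C@]1(CCCCCCCCCCc2ccccc2)C[C@@]2(C)OC(=O)C[C@H]2O1 | target

**Step count and risk**

Total steps: 4. Longest linear sequence: 4.

The three steps most likely to fail, most risky first: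

Step 4 (the proposed new ring expansion). The likely failure modes are:
- alkylation of the furanolate at C3 instead of C5, followed by translactonisation onto the enol lactone;
- slow SN2 attack, because the CH2 is flanked by a quaternary carbon and a quaternary carbon is being formed;
- self-Michael dimerisation of 9;
- weak facial control at C6a.

Fallback with known chemistry, setting out from 8: reductive lithiation with lithium 4,4'-di-tert-butylbiphenylide (THF, −78 °C) cleaves the CH2–O bond and gives lithium (2R)-1-lithio-2-methyl-12-phenyldodecan-2-olate F1 (C–O stereocentre of 8 unchanged). Its 1,2-addition to 5 at −78 °C, then water, gives (3R,5S)-3,5-dimethyl-15-phenylpentadec-1-ene-3,5-diol F2 together with its epimer (3S,5S)-3,5-dimethyl-15-phenylpentadec-1-ene-3,5-diol F3, expected near 1:1. The mixture is put through the known hydroxycyclisation–carbonylation–lactonisation of ene-1,3-diols (PdCl2 10 mol%, CuCl2 3 equiv, NaOAc, AcOH, CO 1 atm, rt). F2 gives 11, and F3 gives (3aS,5S,6aS)-5,6a-dimethyl-5-(10-phenyldecyl)tetrahydrofuro[3,2-b]furan-2(3H)-one F4, which is removed by chromatography. The fallback comes back to the route at 11.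

Step 2 (conjugate addition to a polymerisation-prone enone). Fallback setting out from 4: cross-metathesis with hex-5-en-2-one (CC(=O)CCC=C, 3 equiv; second-generation Hoveyda–Grubbs catalyst, CH2Cl2, 40 °C) gives (E)-12-phenyldodec-5-en-2-one F5 (some Z isomer is immaterial). Hydrogenation (H2 1 atm, palladium on carbon, EtOAc, rt) then gives 7, where the route is rejoined.

Step 3 (enantioselectivity with a long-chain alkyl methyl ketone). Fallback setting out from 7: uncatalysed Corey–Chaykovsky epoxidation (Me3S(O)I, NaH, DMSO, rt) gives rac-2-methyl-2-(10-phenyldecyl)oxirane F6. Kinetic resolution by azidolysis follows (TMSN3 0.55 equiv, [N,N'-bis(3,5-di-tert-butylsalicylidene)-1,2-cyclohexanediaminato]CrN3 2 mol%, tert-butyl methyl ether, 0 °C to rt). This converts the R enantiomer into (2R)-1-azido-2-methyl-12-phenyl-2-(trimethylsilyloxy)dodecane F7 and leaves 8, which is isolated by chromatography (at most 50%). The route is rejoined at 8.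

**Further compounds**

F1 | step 4 | lithium (2R)-1-lithio-2-methyl-12-phenyldodecan-2-olate | [Li]C[C@@](C)(O[Li])CCCCCCCCCCc1ccccc1
F2 | step 4 | (3R,5S)-3,5-dimethyl-15-phenylpentadec-1-ene-3,5-diol | C[C@](O)(CCCCCCCCCCc1ccccc1)C[C@@](C=C)(C)O
F3 | step 4 | (3S,5S)-3,5-dimethyl-15-phenylpentadec-1-ene-3,5-diol | C[C@](O)(CCCCCCCCCCc1ccccc1)C[C@](C=C)(C)O
F4 | step 4 | (3aS,5S,6aS)-5,6a-dimethyl-5-(10-phenyldecyl)tetrahydrofuro[3,2-b]furan-2(3H)-one | C[C@]1(CCCCCCCCCCc2ccccc2)C[C@]2(C)OC(=O)C[C@@H]2O1
F5 | step 2 | (E)-12-phenyldodec-5-en-2-one | CC(=O)CC/C=C/CCCCCCc1ccccc1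
F6 | step 3 | rac-2-methyl-2-(10-phenyldecyl)oxirane | CC1(CCCCCCCCCCc2ccccc2)CO1
F7 | step 3 | (2R)-1-azido-2-methyl-12-phenyl-2-(trimethylsilyloxy)dodecane | C[C@@](O[Si](C)(C)C)(CCCCCCCCCCc1ccccc1)CN=[N+]=[N-]
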